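# Design of a total synthesis of CNP0171655.1 (34) by a tether-controlled intramolecular Diels–Alder reaction

## The problem

The target 34 is a labda-7,14-diene: a trans-decalin whose ring B (C5–C10) holds a trisubstituted C7=C8 alkene and, at the ring fusion, a quaternary C10 that carries the oxygenated C20 (as CH2OAc) between the stereocentres C5 and C9. Ring A holds a cis-2α,3α-diol next to the C4 gem-dimethyl group. Only the equatorial O2 is acylated (angelate); the axial, neopentylic O3 is free. The five ring stereocentres can inform one another: C2/C3 can decide the face on which C5 and C10 are made if ring A closes through a chair, and C9 can be tied to C10 through the geometry of a C9=C10 alkene. The sixth stereocentre, the tertiary allylic carbinol C13, is too far from the ring to be controlled by it and has to come from the chiral pool. Three groups limit the late chemistry: the angelate (Z→E isomerisation, conjugate addition), the primary acetate, and the linalyl-type tertiary allylic alcohol (ionisation, and cyclisation onto C8 once the Δ7 alkene exists). They exclude strong acid, strong base and hydride late in the route, so the angelate has to be installed last. The enabling feature is ring B: moving the C7=C8 alkene to C6=C7 as a C7 enol ether turns the ring C5–C6–C7–C8–C9–C10 into a Diels–Alder retron. Its dienophile carbon C10 already carries the activating C20 carbonyl, and C1–C4 of ring A form the tether of a 1,7,9-decatriene.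

## Retrosynthesis

**C2–O acyl bond (34 ⇒ 31 + 32).** The angelate is cut first because it would not survive hydride, fluoride-generated enolates or Pd–H. Triol 31 offers three hydroxyls of very different reactivity: equatorial secondary O2, axial neopentylic O3 and tertiary O13. The forward step therefore only needs an acylation that does not isomerise angelic acid 32, and the mixed anhydride 33 serves this.

**Functional-group adjustments without skeletal change (31 ⇒ 30 ⇒ 29 ⇒ 28 ⇒ 27 ⇒ 26 ⇒ 24).** The acetonide and the C13 silyl ether of 30 are removed together. The Δ7 alkene comes from the more substituted enol triflate 29 of C7 ketone 28, which erases the C8 centre. The ketone is the hydrolysed form of silyl enol ether 27. The C20 acetate comes from alcohol 26 and this from ester 24 (through aldehyde 25). The order is chosen so that hydride meets the ester while C7 is still masked as its enol ether, and so that the acetate only has to tolerate a non-basic triflation.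

**C5–C10 and C8–C9, rings A and B together (24 ⇒ 23).** This is the key cut. An intermolecular Diels–Alder reaction, or a stepwise annulation onto a preformed ring A, would have to form the bond to the quaternary C10 without help. With the C1–C4 tether the same bond forms intramolecularly, and the C4 gem-dimethyl group favours folding. The precursor 23 is acyclic, with only the stereocentres C2, C3 and C13 and two defined alkenes, whereas 24 has two rings and four new stereocentres. The forward reaction must pass through the ester-endo, chair-tether transition state on the face dictated by the cis-acetonide, and the silyl dienol ether must tolerate the temperature.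

**C9=C10 (23 ⇒ 18 + 22).** A Z-selective Horner–Wadsworth–Emmons (Still–Gennari) reaction joins the terpenoid side chain to the core fragment at the last moment before the cycloaddition. An E-selective olefination would give the wrong C9 configuration after cycloaddition. The diene is already masked as silyl enol ether in 18, so the phosphonate anion meets no Michael acceptor within its own molecule. The forward step asks for kinetic Z-selectivity from an α-branched phosphonate.

**Side-chain aldehyde (22 ⇒ 20 ⇒ 19).** (R)-Linalool 19 supplies C11–C16 with C13 in the correct configuration. After silylation to 20, ozonolysis of the electron-rich trisubstituted alkene (through ozonide 21) gives aldehyde 22 and leaves the vinyl group untouched.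

**C5=C6 and the diene (18 ⇒ 17 ⇒ 13 + 16; 13 ⇒ 11).** Soft enolisation of ethyl enone 17 should give the (Z)-silyl enol ether, which places C17 on the outside of the diene. The enone comes from a Wittig reaction of the non-enolisable aldehyde 13 with ylide 16 (from bromoketone 14 through salt 15). A base-free Wittig reaction is chosen over a phosphonate olefination because 13 carries an acidic phosphonoacetate. Aldehyde 13 is unmasked by ozonolysis of the vinyl group of 11 (through ozonide 12). This must happen before the linalool vinyl group enters the molecule.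

**C1–C10 (11 ⇒ 8 + 9).** Alkylating the commercial phosphonate 9 with the triflate 10 of alcohol 8 places phosphorus and the C20 ester on C10 in one step. The cost is an SN2 reaction at a β-oxygenated primary carbon, and that is why the triflate is used.

**C3–C4 and the diol (8 ⇒ 7 ⇒ 6 ⇒ 5 ⇒ 4 ⇒ 2 + 3; 2 ⇒ 1).** Reverse prenylation of (R)-glyceraldehyde acetonide 2 with prenyl bromide 3 forms C3–C4. It brings in the gem-dimethyl carbon and a vinyl group as masked C5, and Felkin–Anh control sets C3 erythro to C2. C2 comes from D-mannitol diacetonide 1. The price is moving the ketal from O1/O2 (4) to O2/O3 (7) through triol 5 and silyl ether 6, then freeing O1 (8). An asymmetric epoxidation of an (E)-allylic alcohol built from neopentyl glycol was also weighed. It reaches the same array only after a net inversion at C2 and the same ketal relocation, and it is longer.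

## Roads not taken

**Alternative 1:** The cut is C10–C20 plus C9–C11, both appended to a preformed decalin. In the forward direction, the triplet state of octalone A1 (a C9=C10 enone with the C8 ketone) adds vinylene carbonate A2 in a [2+2] photocycloaddition to give cyclobutane A3. Later hydrolysis and glycol cleavage open the C20–C11 bond.

- Merits: photochemical bond formation is little affected by crowding at the quaternary C10. C20 and C11 arrive cis in one step. The C8 ketone is an excellent handle for C17 and the Δ7 alkene, through the less substituted enol triflate and methyl coupling; this is regiochemically cleaner than step 19 of the chosen route.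
- Weak points: the ring fusion (C20 relative to H5) rests on the facial behaviour of a twisted enone triplet and is not secured by any element of A1. After cleavage, two aldehyde-level carbons must be told apart next to an epimerisable C9. C12–C16 with C13 must be added without control from the ring. A1 carries only a 3β-oxygen, so C2 oxygenation and inversion at C3 remain.
- Comparison: this road is safer at the quaternary centre and at the alkene. The chosen plan sets against this that all ring stereocentres, the side chain and C13 are in place after one step, under control of purchased stereocentres.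

**Alternative 2:** The cut is C2–C3. In the forward direction, a samarium(II)-mediated pinacol coupling of the 2,3-seco dialdehyde A4 closes ring A as the cis-diol A5, which is the same compound as 31.

- Merits: cis-selective six-ring pinacol closure is dependable. No diol protecting group is needed, so the ketal relocation (steps 3–6) and the acidic unmasking (step 21) of the chosen route disappear. The end game is shared.
- Weak points: the strategy does not address ring B. A4 must already contain C5, C9 and the quaternary C10 on a monocyclic cyclohexene. Both cis-diols (2α,3α and 2β,3β) are possible, and only the C10 substituents discriminate between them. The C3 aldehyde is neopentylic and the C2 aldehyde is enolisable.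
- Comparison: this road is gentler on the late functional groups. The chosen plan uses the diol as the source of all core stereochemistry instead of creating it last under weak control.

**Alternative 3:** The cut is C4–C5. In the forward direction, a chiral copper hydride catalyst converts the allene of the prochiral dione A6 into an allylcopper species. Its dimethylated carbon adds to one of the two enantiotopic ketones and gives hydroxy ketone A7.

- Merits: the quaternary C10 is set catalytically from an achiral, easily made dione. The Δ2 alkene of A7 is well placed for an α-face dihydroxylation to the 2α,3α-diol.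
- Weak points: A7 has a tertiary C5 hydroxyl that must be replaced by hydrogen trans to C20. Ring B still lacks the C9 side chain, C17 and the alkene. C13 is untouched. Carbonyl addition through the fully substituted allyl terminus next to a quaternary carbon is demanding.
- Comparison: this road is superior in asymmetric economy and needs no diol protecting group. The chosen plan delivers C5–H, the C9 side chain and the C7 handle in the same step that makes C10.

Key step: step 15

## Route

Remark: labdane numbering (C1–C20) is used throughout. C10 of 11–18 is a mixture of epimers that is erased in step 14, and the C8 configuration of 24–28 (8β-methyl, as expected from the cycloaddition) is erased in step 19.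
Remark: (R)-linalool 19 of high enantiomeric purity is assumed; material of lower purity would carry the C13 epimer through the route.

Step 1
Reactants: 1 1,2:5,6-di-O-isopropylidene-D-mannitol
Product: 2 (R)-2,2-dimethyl-1,3-dioxolane-4-carbaldehyde
Conditions: NaIO4, sat. aq. NaHCO3, CH2Cl2, 23 °C; used crude
Reagents that add atoms: none
Why: Malaprade glycol cleavage of the central diol gives two equivalents of the aldehyde. The stereocentre (later C2) comes unchanged from D-mannitol, and immediate use avoids oligomerisation.

Step 2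
Reactants: 2 (R)-2,2-dimethyl-1,3-dioxolane-4-carbaldehyde; 3 prenyl bromide (1-bromo-3-methylbut-2-ene)
Product: 4 (1S)-1-[(4R)-2,2-dimethyl-1,3-dioxolan-4-yl]-2,2-dimethylbut-3-en-1-ol
Conditions: Zn dust, THF/sat. aq. NH4Cl, 0 → 23 °C
Reagents that add atoms: none
Why: In this Barbier-type zinc allylation the prenylzinc species reacts through its γ-carbon (SE2′), forming C3–C4 with the gem-dimethyl carbon and a vinyl group as masked C5. C3 is set by Felkin–Anh addition anti to the α-C–O bond (erythro adduct); the minor syn epimer is removed by chromatography.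

Step 3
Reactants: 4 (1S)-1-[(4R)-2,2-dimethyl-1,3-dioxolan-4-yl]-2,2-dimethylbut-3-en-1-ol
Product: 5 (2R,3S)-4,4-dimethylhex-5-ene-1,2,3-triol
Conditions: AcOH/H2O (4:1), 40 °C
Reagents that add atoms: none
Why: Acid-catalysed ketal hydrolysis. The terminal ketal must go because it blocks O1/O2, whereas the tether needs O2/O3 bridged.

Step 4
Reactants: 5 (2R,3S)-4,4-dimethylhex-5-ene-1,2,3-triol
Product: 6 (2R,3S)-1-[(tert-butyldiphenylsilyl)oxy]-4,4-dimethylhex-5-ene-2,3-diol
Conditions: TBDPSCl (1.05 equiv), imidazole, CH2Cl2/DMF, 0 °C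
Reagents that add atoms: tert-butyldiphenylsilyl chloride, CC(C)(C)[Si](Cl)(c1ccccc1)c1ccccc1
Why: Sterically controlled silylation of the only primary hydroxyl; the bulky silyl chloride should leave the secondary and the neopentylic hydroxyl untouched.

Step 5
Reactants: 6 (2R,3S)-1-[(tert-butyldiphenylsilyl)oxy]-4,4-dimethylhex-5-ene-2,3-diol
Product: 7 tert-butyl{[(4R,5S)-2,2-dimethyl-5-(2-methylbut-3-en-2-yl)-1,3-dioxolan-4-yl]methoxy}diphenylsilane
Conditions: 2,2-dimethoxypropane, PPTS (cat.), CH2Cl2, 23 °C
Reagents that add atoms: 2,2-dimethoxypropane, COC(C)(C)OC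
Why: Acid-catalysed transketalisation can now engage only O2/O3 and gives the cis-dioxolane of the erythro diol. No stereocentre is touched.

Step 6
Reactants: 7 tert-butyl{[(4R,5S)-2,2-dimethyl-5-(2-methylbut-3-en-2-yl)-1,3-dioxolan-4-yl]methoxy}diphenylsilane
Product: 8 [(4R,5S)-2,2-dimethyl-5-(2-methylbut-3-en-2-yl)-1,3-dioxolan-4-yl]methanol
Conditions: TBAF, THF, 0 → 23 °C
Reagents that add atoms: none
Why: Fluoride-induced desilylation frees the C1 hydroxyl; the ketal and the alkene are inert.

Step 7
Reactants: 8 [(4R,5S)-2,2-dimethyl-5-(2-methylbut-3-en-2-yl)-1,3-dioxolan-4-yl]methanol; 9 methyl bis(2,2,2-trifluoroethyl)phosphonoacetate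
Product: 11 methyl 2-[bis(2,2,2-trifluoroethoxy)phosphoryl]-3-[(4R,5S)-2,2-dimethyl-5-(2-methylbut-3-en-2-yl)-1,3-dioxolan-4-yl]propanoate (both C10 epimers), via primary triflate 10 (not isolated)
Conditions: Tf2O, 2,6-lutidine, CH2Cl2, −78 °C; then sodium salt of 9 (from NaH, 2.5 equiv), THF/DMPU, −40 → 0 °C
Reagents that add atoms: none
Why: C-alkylation of a stabilised phosphonoacetate carbanion forms C1–C10. The triflate is used because a β-oxygenated primary centre is a sluggish SN2 electrophile as halide, and excess anion suppresses dialkylation.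

Step 8
Reactants: 11 methyl 2-[bis(2,2,2-trifluoroethoxy)phosphoryl]-3-[(4R,5S)-2,2-dimethyl-5-(2-methylbut-3-en-2-yl)-1,3-dioxolan-4-yl]propanoate
Product: 13 methyl 2-[bis(2,2,2-trifluoroethoxy)phosphoryl]-3-[(4R,5S)-2,2-dimethyl-5-(2-methyl-1-oxopropan-2-yl)-1,3-dioxolan-4-yl]propanoate, via ozonide 12 (not isolated)
Conditions: O3, CH2Cl2, −78 °C; then PPh3, −78 → 23 °C
Reagents that add atoms: ozone, [O-][O+]=O
Why: Ozonolysis of the only alkene unmasks C5 as a non-enolisable α-quaternary aldehyde. This is done before the second vinyl group (C14=C15) enters the molecule.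

Step 9
Reactants: 14 1-bromobutan-2-one
Product: 16 1-(triphenyl-λ5-phosphanylidene)butan-2-one, via (2-oxobutyl)triphenylphosphonium bromide 15 (not isolated)
Conditions: PPh3, toluene, 23 → 60 °C; then aq. NaOH, CH2Cl2
Reagents that add atoms: triphenylphosphine, c1ccc(cc1)P(c1ccccc1)c1ccccc1
Why: Quaternisation of the α-bromoketone and deprotonation of the acidic phosphonium salt give the stabilised acyl ylide that carries C6, C7, C8 and C17.

Step 10
Reactants: 13 methyl 2-[bis(2,2,2-trifluoroethoxy)phosphoryl]-3-[(4R,5S)-2,2-dimethyl-5-(2-methyl-1-oxopropan-2-yl)-1,3-dioxolan-4-yl]propanoate; 16 1-(triphenyl-λ5-phosphanylidene)butan-2-one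
Product: 17 methyl 2-[bis(2,2,2-trifluoroethoxy)phosphoryl]-3-{(4R,5S)-2,2-dimethyl-5-[(3E)-2-methyl-5-oxohept-3-en-2-yl]-1,3-dioxolan-4-yl}propanoate
Conditions: toluene, 100 °C
Reagents that add atoms: none
Why: Wittig reaction of a stabilised ylide gives the (E)-C5=C6 enone. The neutral ylide is too weak a base to deprotonate the phosphonoacetate, so no intramolecular olefination of the aldehyde by its own phosphonate is expected.

Step 11
Reactants: 17 methyl 2-[bis(2,2,2-trifluoroethoxy)phosphoryl]-3-{(4R,5S)-2,2-dimethyl-5-[(3E)-2-methyl-5-oxohept-3-en-2-yl]-1,3-dioxolan-4-yl}propanoate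
Product: 18 methyl 2-[bis(2,2,2-trifluoroethoxy)phosphoryl]-3-{(4R,5S)-5-[(3E,5Z)-5-(tert-butyldimethylsilyloxy)-2-methylhepta-3,5-dien-2-yl]-2,2-dimethyl-1,3-dioxolan-4-yl}propanoate
Conditions: TBSOTf, Et3N, CH2Cl2, −78 → 0 °C
Reagents that add atoms: tert-butyldimethylsilyl triflate, CC(C)(C)[Si](C)(C)OS(=O)(=O)C(F)(F)F
Why: Soft enolisation of the ethyl ketone gives the 2-silyloxy diene with the (Z)-enol ether geometry (C17 outside). Masking the enone here removes the Michael acceptor before the phosphonate is deprotonated in step 14.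

Step 12
Reactants: 19 (R)-linalool
Product: 20 triethyl{[(3R)-3,7-dimethylocta-1,6-dien-3-yl]oxy}silane
Conditions: TESOTf, 2,6-lutidine, CH2Cl2, −78 → 0 °C
Reagents that add atoms: triethylsilyl triflate, CC[Si](CC)(CC)OS(=O)(=O)C(F)(F)F
Why: Silylation of the tertiary allylic alcohol with the reactive silyl triflate and a hindered base; C13 is untouched.

Step 13
Reactants: 20 triethyl{[(3R)-3,7-dimethylocta-1,6-dien-3-yl]oxy}silane
Product: 22 (4R)-4-methyl-4-(triethylsilyloxy)hex-5-enal, via ozonide 21 (not isolated)
Conditions: O3 (1 equiv, Sudan Red 7B end point), CH2Cl2, −78 °C; then PPh3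
Reagents that add atoms: ozone, [O-][O+]=O
Why: Chemoselective ozonolysis: the trisubstituted alkene reacts far faster than the monosubstituted vinyl group next to the quaternary carbinol carbon, and an indicator dye marks the end point.

Step 14
Reactants: 18 methyl 2-[bis(2,2,2-trifluoroethoxy)phosphoryl]-3-{(4R,5S)-5-[(3E,5Z)-5-(tert-butyldimethylsilyloxy)-2-methylhepta-3,5-dien-2-yl]-2,2-dimethyl-1,3-dioxolan-4-yl}propanoate; 22 (4R)-4-methyl-4-(triethylsilyloxy)hex-5-enal
Product: 23 methyl (2Z,6R)-2-({(4R,5S)-5-[(3E,5Z)-5-(tert-butyldimethylsilyloxy)-2-methylhepta-3,5-dien-2-yl]-2,2-dimethyl-1,3-dioxolan-4-yl}methyl)-6-methyl-6-(triethylsilyloxy)octa-2,7-dienoate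
Conditions: KHMDS, 18-crown-6, THF, −78 °C; then 22; pH 7 work-up, Et3N-deactivated silica
Reagents that add atoms: none
Why: Still–Gennari variant of the Horner–Wadsworth–Emmons reaction: with the electron-poor phosphonate and a dissociated potassium counter-ion, elimination from the kinetic adduct outruns equilibration, so C11 ends up cis to the ester (Z). The C10 epimer mixture converges here.

Step 15
Reactants: 23 methyl (2Z,6R)-2-({(4R,5S)-5-[(3E,5Z)-5-(tert-butyldimethylsilyloxy)-2-methylhepta-3,5-dien-2-yl]-2,2-dimethyl-1,3-dioxolan-4-yl}methyl)-6-methyl-6-(triethylsilyloxy)octa-2,7-dienoate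
Product: 24 methyl (13R)-7-(tert-butyldimethylsilyloxy)-2α,3α-(isopropylidenedioxy)-13-(triethylsilyloxy)-8β-methyl-labda-6,14-dien-20-oate (5α-H, 8α-H, 9α-H)
Conditions: toluene (0.01 M), BHT (cat.), base-washed sealed tube, 165 °C
Reagents that add atoms: none
Why: This is a thermal, concerted but asynchronous normal-demand [4+2] cycloaddition, the type 1 intramolecular Diels–Alder reaction of a 1,7,9-decatriene; the closest known cases are 2-silyloxy-diene decatrienes with α-tethered acrylates that give angularly functionalised trans-decalins. The tether enforces the electronically favoured pairing of C8 (the enol ether β-carbon) with C9 (the enoate β-carbon). Ring B closes as the cyclohexene of the cycloaddition (C5–C10 and C8–C9), and ring A closes in the fused mode as the six-membered carbocycle spanned by C1–C4 in a chair-like arrangement. The C9/C10 relation follows from suprafacial addition to the (Z)-enoate (C11 cis to C20). The trans ring fusion follows from the ester-endo, tether-anti transition state (C20 anti to H5). C8 (8β-methyl) follows from the (Z)-enol ether and is discarded in step 19. The absolute sense is set by the cis-acetonide: the reactive chair has O3 axial and O2 equatorial, whereas addition to the other diene face would place O2 axial against the C10 ester and a C4 methyl. The step needs endo and facial selectivity; the alkene geometries, the C4 gem-dimethyl group (folding) and the rigid ketal secure them, and BHT with base-washed glass protects the silyl enol ether.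

Step 16
Reactants: 24 methyl (13R)-7-(tert-butyldimethylsilyloxy)-2α,3α-(isopropylidenedioxy)-13-(triethylsilyloxy)-8β-methyl-labda-6,14-dien-20-oate
Product: 26 (13R)-7-(tert-butyldimethylsilyloxy)-2α,3α-(isopropylidenedioxy)-13-(triethylsilyloxy)-8β-methyl-labda-6,14-dien-20-ol, via C20 aldehyde 25 (not isolated)
Conditions: DIBAL-H (excess), CH2Cl2, −78 → 0 °C; Rochelle salt
Reagents that add atoms: none
Why: Hydride reduction of the angular ester through the aldehyde. It is done while C7 is still a silyl enol ether, so no ketone is exposed to hydride; the silyl ethers, the ketal and the alkenes are inert.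

Step 17
Reactants: 26 (13R)-7-(tert-butyldimethylsilyloxy)-2α,3α-(isopropylidenedioxy)-13-(triethylsilyloxy)-8β-methyl-labda-6,14-dien-20-ol
Product: 27 (13R)-20-acetoxy-7-(tert-butyldimethylsilyloxy)-2α,3α-(isopropylidenedioxy)-13-(triethylsilyloxy)-8β-methyl-labda-6,14-diene
Conditions: Ac2O, pyridine, DMAP (cat.), CH2Cl2, 23 °C
Reagents that add atoms: acetic anhydride, CC(=O)OC(C)=O
Why: DMAP-catalysed acetylation of the only free hydroxyl (neopentylic but primary) installs the C20 acetate of the target.

Step 18
Reactants: 27 (13R)-20-acetoxy-7-(tert-butyldimethylsilyloxy)-2α,3α-(isopropylidenedioxy)-13-(triethylsilyloxy)-8β-methyl-labda-6,14-diene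
Product: 28 (13R)-20-acetoxy-2α,3α-(isopropylidenedioxy)-13-(triethylsilyloxy)-8β-methyl-labd-14-en-7-one
Conditions: TBAF (1.1 equiv), AcOH (1.2 equiv), THF, −20 → 0 °C
Reagents that add atoms: none
Why: Buffered fluoride cleaves the Si–O bond of the enol ether far faster than that of the hindered tertiary triethylsilyl ether, and the enolate is protonated at C6 by acetic acid. The acetate survives the buffered medium, and any epimerisation at C8 is of no consequence.

Step 19
Reactants: 28 (13R)-20-acetoxy-2α,3α-(isopropylidenedioxy)-13-(triethylsilyloxy)-8β-methyl-labd-14-en-7-one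
Product: 29 (13R)-20-acetoxy-2α,3α-(isopropylidenedioxy)-13-(triethylsilyloxy)labda-7,14-dien-7-yl trifluoromethanesulfonate
Conditions: Tf2O, 2,6-di-tert-butyl-4-methylpyridine, CH2Cl2, 0 → 23 °C
Reagents that add atoms: trifluoromethanesulfonic anhydride, O=S(=O)(OS(=O)(=O)C(F)(F)F)C(F)(F)F
Why: Electrophilic O-triflation of the ketone followed by proton loss from the more substituted α-carbon (Stang-type vinyl triflate synthesis) should favour the tetrasubstituted C7=C8 enol triflate. This direction also relieves the syn-axial contact of the C8 methyl with the C10 substituent, and the non-nucleophilic base spares acetate, ketal and silyl ether.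

Step 20
Reactants: 29 (13R)-20-acetoxy-2α,3α-(isopropylidenedioxy)-13-(triethylsilyloxy)labda-7,14-dien-7-yl trifluoromethanesulfonate
Product: 30 (13R)-20-acetoxy-2α,3α-(isopropylidenedioxy)-13-(triethylsilyloxy)labda-7,14-diene
Conditions: Pd(OAc)2 (cat.), PPh3, HCO2H, Bu3N, DMF, 60 °C
Reagents that add atoms: none
Why: Palladium-catalysed formate reduction of the enol triflate (oxidative addition, decarboxylation of the formate complex, C–H reductive elimination) replaces OTf by H with the alkene fixed at C7=C8. Isolated alkenes and the non-allylic acetate do not react.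

Step 21
Reactants: 30 (13R)-20-acetoxy-2α,3α-(isopropylidenedioxy)-13-(triethylsilyloxy)labda-7,14-diene
Product: 31 (13R)-20-acetoxylabda-7,14-diene-2α,3α,13-triol
Conditions: PPTS, MeOH, 50 °C
Reagents that add atoms: none
Why: Acid-catalysed methanolysis removes the ketal (transketalisation) and the triethylsilyl ether in one operation. The weak pyridinium acid is chosen so that the tertiary allylic carbinol does not ionise and the Δ7 alkene is not protonated.

Step 22
Reactants: 31 (13R)-20-acetoxylabda-7,14-diene-2α,3α,13-triol; 32 angelic acid [(Z)-2-methylbut-2-enoic acid]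
Product: 34 (13R)-20-acetoxy-2α-(angeloyloxy)labda-7,14-diene-3α,13-diol (CNP0171655.1), via angelic 2,4,6-trichlorobenzoic anhydride 33 (not isolated)
Conditions: 32, 2,4,6-trichlorobenzoyl chloride, Et3N, toluene, 23 °C; then 31, 60 °C
Reagents that add atoms: none
Why: Yamaguchi-type mixed-anhydride esterification, run without a nucleophilic catalyst so that the angelate is not isomerised to the tiglate. The equatorial O2 should react much faster than the axial O3 beside the gem-dimethyl group and the tertiary O13.

## Compound list

1 | 1,2:5,6-di-O-isopropylidene-D-mannitol | CC1(C)OC[C@@H](O1)[C@@H](O)[C@H](O)[C@H]1COC(C)(C)O1 | starting material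
2 | (R)-2,2-dimethyl-1,3-dioxolane-4-carbaldehyde | O=C[C@H]1COC(C)(C)O1 | intermediate
3 | prenyl bromide (1-bromo-3-methylbut-2-ene) | CC(C)=CCBr | starting material
4 | (1S)-1-[(4R)-2,2-dimethyl-1,3-dioxolan-4-yl]-2,2-dimethylbut-3-en-1-ol | C=CC(C)(C)[C@H](O)[C@H]1COC(C)(C)O1 | intermediate
5 | (2R,3S)-4,4-dimethylhex-5-ene-1,2,3-triol | C=CC(C)(C)[C@H](O)[C@H](O)CO | intermediate
6 | (2R,3S)-1-[(tert-butyldiphenylsilyl)oxy]-4,4-dimethylhex-5-ene-2,3-diol | C=CC(C)(C)[C@H](O)[C@H](O)CO[Si](c1ccccc1)(c1ccccc1)C(C)(C)C | intermediate
7 | tert-butyl{[(4R,5S)-2,2-dimethyl-5-(2-methylbut-3-en-2-yl)-1,3-dioxolan-4-yl]methoxy}diphenylsilane | C=CC(C)(C)[C@@H]1OC(C)(C)O[C@@H]1CO[Si](c1ccccc1)(c1ccccc1)C(C)(C)C | intermediate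
8 | [(4R,5S)-2,2-dimethyl-5-(2-methylbut-3-en-2-yl)-1,3-dioxolan-4-yl]methanol | C=CC(C)(C)[C@@H]1OC(C)(C)O[C@@H]1CO | intermediate
9 | methyl bis(2,2,2-trifluoroethyl)phosphonoacetate | COC(=O)CP(=O)(OCC(F)(F)F)OCC(F)(F)F | starting material
10 | [(4R,5S)-2,2-dimethyl-5-(2-methylbut-3-en-2-yl)-1,3-dioxolan-4-yl]methyl trifluoromethanesulfonate | C=CC(C)(C)[C@@H]1OC(C)(C)O[C@@H]1COS(=O)(=O)C(F)(F)F | intermediate (not isolated)
11 | methyl 2-[bis(2,2,2-trifluoroethoxy)phosphoryl]-3-[(4R,5S)-2,2-dimethyl-5-(2-methylbut-3-en-2-yl)-1,3-dioxolan-4-yl]propanoate (C10 epimers) | C=CC(C)(C)[C@@H]1OC(C)(C)O[C@@H]1CC(C(=O)OC)P(=O)(OCC(F)(F)F)OCC(F)(F)F | intermediate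
12 | ozonide (1,2,4-trioxolane) of 11 | CC(C)(C1OCOO1)[C@@H]2OC(C)(C)O[C@@H]2CC(C(=O)OC)P(=O)(OCC(F)(F)F)OCC(F)(F)F | intermediate (not isolated)
13 | methyl 2-[bis(2,2,2-trifluoroethoxy)phosphoryl]-3-[(4R,5S)-2,2-dimethyl-5-(2-methyl-1-oxopropan-2-yl)-1,3-dioxolan-4-yl]propanoate | O=CC(C)(C)[C@@H]1OC(C)(C)O[C@@H]1CC(C(=O)OC)P(=O)(OCC(F)(F)F)OCC(F)(F)F | intermediate
14 | 1-bromobutan-2-one | CCC(=O)CBr | starting material
15 | (2-oxobutyl)triphenylphosphonium bromide | CCC(=O)C[P+](c1ccccc1)(c1ccccc1)c1ccccc1.[Br-] | intermediate (not isolated)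
16 | 1-(triphenyl-λ5-phosphanylidene)butan-2-one | CCC(=O)C=P(c1ccccc1)(c1ccccc1)c1ccccc1 | intermediate
17 | methyl 2-[bis(2,2,2-trifluoroethoxy)phosphoryl]-3-{(4R,5S)-2,2-dimethyl-5-[(3E)-2-methyl-5-oxohept-3-en-2-yl]-1,3-dioxolan-4-yl}propanoate | CCC(=O)/C=C/C(C)(C)[C@@H]1OC(C)(C)O[C@@H]1CC(C(=O)OC)P(=O)(OCC(F)(F)F)OCC(F)(F)F | intermediate
18 | methyl 2-[bis(2,2,2-trifluoroethoxy)phosphoryl]-3-{(4R,5S)-5-[(3E,5Z)-5-(tert-butyldimethylsilyloxy)-2-methylhepta-3,5-dien-2-yl]-2,2-dimethyl-1,3-dioxolan-4-yl}propanoate | C/C=C(O[Si](C)(C)C(C)(C)C)/C=C/C(C)(C)[C@@H]1OC(C)(C)O[C@@H]1CC(C(=O)OC)P(=O)(OCC(F)(F)F)OCC(F)(F)F | intermediate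
19 | (R)-linalool | C=C[C@](C)(O)CCC=C(C)C | starting material
20 | triethyl{[(3R)-3,7-dimethylocta-1,6-dien-3-yl]oxy}silane | C=C[C@](C)(O[Si](CC)(CC)CC)CCC=C(C)C | intermediate
21 | ozonide (3,3-dimethyl-1,2,4-trioxolane) of 20 | C=C[C@](C)(O[Si](CC)(CC)CC)CCC1OC(C)(C)OO1 | intermediate (not isolated)
22 | (4R)-4-methyl-4-(triethylsilyloxy)hex-5-enal | C=C[C@](C)(O[Si](CC)(CC)CC)CCC=O | intermediate
23 | methyl (2Z,6R)-2-({(4R,5S)-5-[(3E,5Z)-5-(tert-butyldimethylsilyloxy)-2-methylhepta-3,5-dien-2-yl]-2,2-dimethyl-1,3-dioxolan-4-yl}methyl)-6-methyl-6-(triethylsilyloxy)octa-2,7-dienoate | C=C[C@](C)(O[Si](CC)(CC)CC)CC/C=C(\C(=O)OC)C[C@H]1OC(C)(C)O[C@H]1C(C)(C)/C=C/C(O[Si](C)(C)C(C)(C)C)=C/C | intermediate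
24 | methyl (13R)-7-(tert-butyldimethylsilyloxy)-2α,3α-(isopropylidenedioxy)-13-(triethylsilyloxy)-8β-methyl-labda-6,14-dien-20-oate | C=C[C@](C)(O[Si](CC)(CC)CC)CC[C@H]1[C@@H](C)C(O[Si](C)(C)C(C)(C)C)=C[C@H]2C(C)(C)[C@@H]3OC(C)(C)O[C@@H]3C[C@]12C(=O)OC | intermediate
25 | (13R)-7-(tert-butyldimethylsilyloxy)-2α,3α-(isopropylidenedioxy)-13-(triethylsilyloxy)-8β-methyl-labda-6,14-dien-20-al | C=C[C@](C)(O[Si](CC)(CC)CC)CC[C@H]1[C@@H](C)C(O[Si](C)(C)C(C)(C)C)=C[C@H]2C(C)(C)[C@@H]3OC(C)(C)O[C@@H]3C[C@]12C=O | intermediate (not isolated)
26 | (13R)-7-(tert-butyldimethylsilyloxy)-2α,3α-(isopropylidenedioxy)-13-(triethylsilyloxy)-8β-methyl-labda-6,14-dien-20-ol | C=C[C@](C)(O[Si](CC)(CC)CC)CC[C@H]1[C@@H](C)C(O[Si](C)(C)C(C)(C)C)=C[C@H]2C(C)(C)[C@@H]3OC(C)(C)O[C@@H]3C[C@]12CO | intermediate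
27 | (13R)-20-acetoxy-7-(tert-butyldimethylsilyloxy)-2α,3α-(isopropylidenedioxy)-13-(triethylsilyloxy)-8β-methyl-labda-6,14-diene | C=C[C@](C)(O[Si](CC)(CC)CC)CC[C@H]1[C@@H](C)C(O[Si](C)(C)C(C)(C)C)=C[C@H]2C(C)(C)[C@@H]3OC(C)(C)O[C@@H]3C[C@]12COC(C)=O | intermediate
28 | (13R)-20-acetoxy-2α,3α-(isopropylidenedioxy)-13-(triethylsilyloxy)-8β-methyl-labd-14-en-7-one | C=C[C@](C)(O[Si](CC)(CC)CC)CC[C@H]1[C@@H](C)C(=O)C[C@H]2C(C)(C)[C@@H]3OC(C)(C)O[C@@H]3C[C@]12COC(C)=O | intermediate
29 | (13R)-20-acetoxy-2α,3α-(isopropylidenedioxy)-13-(triethylsilyloxy)labda-7,14-dien-7-yl trifluoromethanesulfonate | C=C[C@](C)(O[Si](CC)(CC)CC)CC[C@H]1C(C)=C(OS(=O)(=O)C(F)(F)F)C[C@H]2C(C)(C)[C@@H]3OC(C)(C)O[C@@H]3C[C@]12COC(C)=O | intermediate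
30 | (13R)-20-acetoxy-2α,3α-(isopropylidenedioxy)-13-(triethylsilyloxy)labda-7,14-diene | C=C[C@](C)(O[Si](CC)(CC)CC)CC[C@H]1C(C)=CC[C@H]2C(C)(C)[C@@H]3OC(C)(C)O[C@@H]3C[C@]12COC(C)=O | intermediate
31 | (13R)-20-acetoxylabda-7,14-diene-2α,3α,13-triol | C=C[C@](C)(O)CC[C@H]1C(C)=CC[C@H]2C(C)(C)[C@H](O)[C@H](O)C[C@]12COC(C)=O | intermediate
32 | angelic acid [(Z)-2-methylbut-2-enoic acid] | C/C=C(/C)C(=O)O | starting material
33 | angelic 2,4,6-trichlorobenzoic anhydride | C/C=C(/C)C(=O)OC(=O)c1c(Cl)cc(Cl)cc1Cl | intermediate (not isolated)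
34 | (13R)-20-acetoxy-2α-(angeloyloxy)labda-7,14-diene-3α,13-diol (CNP0171655.1) | C=C[C@](C)(O)CC[C@H]1C(C)=CC[C@H]2C(C)(C)[C@H](O)[C@H](OC(=O)/C(C)=C\C)C[C@]12COC(C)=O | target

## Step count and weak points

Total step count: 22. Longest linear sequence: 19 steps (steps 1–8, 10, 11 and 14–22); steps 9, 12 and 13 are side branches.

**Step 15 (key step).** The most likely failure is a cycloaddition that is too slow. The new C5–C10 bond joins a carbon next to the quaternary C4 to a fully substituted carbon, and the dienophile is only a β-alkyl-substituted acrylate. Prolonged heating could then erode the silyl dienol ether or the (Z)-enoate geometry, or open competing exo/cis-fused pathways. The fallback changes the activating group. It sets out from 23: DIBAL-H reduction gives the (2Z)-allylic alcohol F1, and buffered Dess–Martin oxidation gives the (2Z)-enal F2. As an α-substituted acrolein, F2 should cyclise well below 100 °C with a stronger endo preference. Its cycloadduct is aldehyde 25, where the fallback returns to the route (sodium borohydride then gives 26).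

**Step 7.** The weakly nucleophilic, hindered fluorinated phosphonate anion may displace the β-oxygenated triflate too slowly. The triflate could then decompose, or the anion could lose trifluoroethoxide on warming; dialkylation is a lesser concern. The fallback separates C–C bond formation from the choice of phosphorus esters. It sets out from 8 (through 10): the more nucleophilic sodium salt of trimethyl phosphonoacetate is alkylated to the dimethyl phosphonate F3. The phosphorus esters are then exchanged by bromotrimethylsilane/2,6-lutidine followed by oxalyl chloride with catalytic DMF, giving the phosphonic dichloride F4. Treatment with 2,2,2-trifluoroethanol and pyridine returns to the route at 11.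

**Step 14.** The bulky α-substituent may erode the kinetic Z-selectivity. In addition, the acid-sensitive silyl dienol ether may not survive the work-up and the chromatography needed to remove the E-isomer. The fallback changes the order of events so that the olefination is run and purified on robust material. It sets out from 17: Still–Gennari reaction of 17 with 22 gives the enone–enoate F5, which is freed from its E-isomer on ordinary silica. Soft enolisation (TBSOTf, Et3N) then returns to the route at 23. The price is an anion that coexists briefly with the enone at −78 °C.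

**Step 19.** Proton loss after O-triflation may not be regioselective, and the less substituted C6=C7 triflate may form alongside the desired one. Ionising side reactions of the activated ketone are a second risk. The fallback separates regiocontrol from triflation. It sets out from 28: equilibrating silylation (TMSCl, Et3N, DMF, 90 °C) gives the more substituted trimethylsilyl enol ether F6 under thermodynamic control. Fluoride-triggered triflation (CsF, N-phenyltriflimide, DME) then returns to the route at 29.

**Step 22.** Acylation may not stop cleanly at O2: some O3 acylation or acyl migration is possible, and forcing the reaction invites angelate-to-tiglate isomerisation. The fallback replaces substrate control by reagent control. It sets out from 31: dibutyltin oxide (toluene, reflux, water removal) gives the 2,3-O-dibutylstannylene acetal F7, which activates the equatorial oxygen. Acylation with the preformed anhydride 33 at ambient temperature returns to the route at 34.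

## Further compounds

F1 | step 15 | (2Z,6R)-2-({(4R,5S)-5-[(3E,5Z)-5-(tert-butyldimethylsilyloxy)-2-methylhepta-3,5-dien-2-yl]-2,2-dimethyl-1,3-dioxolan-4-yl}methyl)-6-methyl-6-(triethylsilyloxy)octa-2,7-dien-1-ol | C=C[C@](C)(O[Si](CC)(CC)CC)CC/C=C(\CO)C[C@H]1OC(C)(C)O[C@H]1C(C)(C)/C=C/C(O[Si](C)(C)C(C)(C)C)=C/C
F2 | step 15 | (2Z,6R)-2-({(4R,5S)-5-[(3E,5Z)-5-(tert-butyldimethylsilyloxy)-2-methylhepta-3,5-dien-2-yl]-2,2-dimethyl-1,3-dioxolan-4-yl}methyl)-6-methyl-6-(triethylsilyloxy)octa-2,7-dienal | C=C[C@](C)(O[Si](CC)(CC)CC)CC/C=C(\C=O)C[C@H]1OC(C)(C)O[C@H]1C(C)(C)/C=C/C(O[Si](C)(C)C(C)(C)C)=C/C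
F3 | step 7 | methyl 2-(dimethoxyphosphoryl)-3-[(4R,5S)-2,2-dimethyl-5-(2-methylbut-3-en-2-yl)-1,3-dioxolan-4-yl]propanoate | C=CC(C)(C)[C@@H]1OC(C)(C)O[C@@H]1CC(C(=O)OC)P(=O)(OC)OC
F4 | step 7 | methyl 2-(dichlorophosphoryl)-3-[(4R,5S)-2,2-dimethyl-5-(2-methylbut-3-en-2-yl)-1,3-dioxolan-4-yl]propanoate | C=CC(C)(C)[C@@H]1OC(C)(C)O[C@@H]1CC(C(=O)OC)P(=O)(Cl)Cl
F5 | step 14 | methyl (2Z,6R)-2-({(4R,5S)-2,2-dimethyl-5-[(3E)-2-methyl-5-oxohept-3-en-2-yl]-1,3-dioxolan-4-yl}methyl)-6-methyl-6-(triethylsilyloxy)octa-2,7-dienoate | C=C[C@](C)(O[Si](CC)(CC)CC)CC/C=C(\C(=O)OC)C[C@H]1OC(C)(C)O[C@H]1C(C)(C)/C=C/C(=O)CC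
F6 | step 19 | (13R)-20-acetoxy-2α,3α-(isopropylidenedioxy)-13-(triethylsilyloxy)-7-(trimethylsilyloxy)labda-7,14-diene | C=C[C@](C)(O[Si](CC)(CC)CC)CC[C@H]1C(C)=C(O[Si](C)(C)C)C[C@H]2C(C)(C)[C@@H]3OC(C)(C)O[C@@H]3C[C@]12COC(C)=O
F7 | step 22 | (13R)-20-acetoxy-2α,3α-(dibutylstannylenedioxy)labda-7,14-dien-13-ol | C=C[C@](C)(O)CC[C@H]1C(C)=CC[C@H]2C(C)(C)[C@@H]3O[Sn](CCCC)(CCCC)O[C@@H]3C[C@]12COC(C)=O
A1 | alternative 1 | 3β-(tert-butyldimethylsilyloxy)-4,4-dimethyl-octal-9(10)-en-8-one (5α-H, labdane numbering) | O=C1CC[C@H]2C(C)(C)[C@@H](O[Si](C)(C)C(C)(C)C)CCC2=C1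
A2 | alternative 1 | vinylene carbonate | O=C1OC=CO1
A3 | alternative 1 | cyclobutane-fused carbonate photoadduct | O=C4O[C@@H]3[C@H]1C(=O)CC[C@H]2C(C)(C)[C@@H](O[Si](C)(C)C(C)(C)C)CC[C@]12[C@@H]3O4
A4 | alternative 2 | 2,3-seco-dialdehyde (20-acetoxy-13-hydroxy-2,3-secolabda-7,14-diene-2,3-dial) | C=C[C@](C)(O)CC[C@H]1C(C)=CC[C@@H](C(C)(C)C=O)[C@@]1(CC=O)COC(C)=O
A5 | alternative 2 | (13R)-20-acetoxylabda-7,14-diene-2α,3α,13-triol (2α,3α-diol, identical with 31) | C=C[C@](C)(O)CC[C@H]1C(C)=CC[C@H]2C(C)(C)[C@H](O)[C@H](O)C[C@]12COC(C)=O
A6 | alternative 3 | 2-[(tert-butyldimethylsilyloxy)methyl]-2-(4-methylpenta-2,3-dien-1-yl)cyclohexane-1,3-dione | O=C1CCCC(=O)C1(CC=C=C(C)C)CO[Si](C)(C)C(C)(C)C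
A7 | alternative 3 | 5-hydroxy-4,4-dimethyl-20-silyloxy-octal-2-en-9-one (labdane numbering) | O=C1CCC[C@]2(O)C(C)(C)C=CC[C@]12CO[Si](C)(C)C(C)(C)C
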